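**Retrosynthetic overview**
- Ring B is closed in the last step: the C1–C8 bond forms by cationic cyclisation of the fully unprotected, dearomatised acylphloroglucinol (tertiary cation from an isopropenyl side chain, attacked by the prenylated enol carbon), which gives the target directly.
- That precursor comes from C-prenylation at the future C1. Until then this carbon is kept silent as an allyl ester, which is removed together with the two catechol allyl ethers by palladium-mediated deallylation–decarboxylation.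
- The quaternary future C5 is built on the single free ring carbon by two C-alkylations: geranyl bromide, then a chiral primary triflate (dearomatisation).
- Aromatic core: Hoesch acylation of allyl 2,4,6-trihydroxybenzoate with 3,4-bis(allyloxy)benzonitrile. Triflate: Evans deconjugative α-geranylation of an N-(3-methylbut-2-enoyl)oxazolidinone (sets the future C7), reduction, triflation.
- Ring order: ring A (the phloroglucinol ring) is bought aromatic and dearomatised in step 9; ring B is formed in step 12; the catechol ring is bought.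

Names: geranyl = (2E)-3,7-dimethylocta-2,6-dien-1-yl; prenyl = 3-methylbut-2-en-1-yl; allyl = prop-2-en-1-yl.
Assumption: enolised triketones are drawn as one tautomer and descriptors refer to that drawing; the unwanted quaternary-carbon epimer formed in the dearomatising alkylation is removed there and is referred to only in words.

**Step 1**
Reactants: 1 2,4,6-trihydroxybenzoic acid
Product: 2 allyl 2,4,6-trihydroxybenzoate
Conditions: allyl bromide (1.05 equiv), KHCO3 (1.1 equiv), DMF, 25 °C
Reagents that add atoms: allyl bromide, C=CCBr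
Why: SN2 O-alkylation of the carboxylate (esterification), in which one equivalent of KHCO3 ionises only the strongly acidic carboxyl group while the chelated phenols stay protonated, so neither a ring carbon nor a phenol oxygen is allylated and no stereocentre is formed.

**Step 2**
Reactants: 3 3,4-dihydroxybenzonitrile
Product: 4 3,4-bis(allyloxy)benzonitrile
Conditions: allyl bromide (2.4 equiv), K2CO3, DMF, 60 °C
Reagents that add atoms: allyl bromide, C=CCBr
Why: Williamson ether synthesis masks the catechol, which would otherwise be O-alkylated in steps 8 and 9, as allyl ethers that tolerate HCl, hydroxide and amide bases and are later removed with zerovalent palladium.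

**Step 3**
Reactants: 2 allyl 2,4,6-trihydroxybenzoate; 4 3,4-bis(allyloxy)benzonitrile
Product: 6 allyl 3-[3,4-bis(allyloxy)benzoyl]-2,4,6-trihydroxybenzoate, via ketiminium chloride 5 (not isolated)
Conditions: ZnCl2, HCl (g), Et2O, 0 °C → rt; then H2O, 70 °C
Reagents that add atoms: water, O
Why: Houben–Hoesch acylation, in which the HCl/ZnCl2-activated nitrile attacks one of the two equivalent free carbons of the still strongly activated trihydroxybenzoate and the ketiminium salt is hydrolysed to the diaryl ketone, leaving exactly one unsubstituted ring carbon.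

**Step 4**
Reactants: 7 (S)-4-benzyl-1,3-oxazolidin-2-one; 8 3-methylbut-2-enoyl chloride
Product: 9 (4S)-4-benzyl-3-(3-methylbut-2-enoyl)-1,3-oxazolidin-2-one
Conditions: n-BuLi, THF, −78 °C; then 8, −78 → 0 °C
Reagents that add atoms: none
Why: N-acylation of the lithiated Evans oxazolidinone by the acid chloride attaches the auxiliary without forming a new stereocentre.

**Step 5**
Reactants: 9 (4S)-4-benzyl-3-(3-methylbut-2-enoyl)-1,3-oxazolidin-2-one; 10 geranyl bromide
Product: 11 (4S)-4-benzyl-3-[(2S,4E)-5,9-dimethyl-2-(prop-1-en-2-yl)deca-4,8-dienoyl]-1,3-oxazolidin-2-one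
Conditions: NaN(SiMe3)2, THF, −78 °C; then 10, −78 → −30 °C
Reagents that add atoms: none
Why: Evans asymmetric deconjugative alkylation, in which γ-deprotonation gives the chelated Z-dienolate that geranyl bromide attacks at the α-carbon on the face away from the benzyl group, setting the 2S centre (the future C7) with the alkene moved out of conjugation.

**Step 6**
Reactants: 11 (4S)-4-benzyl-3-[(2S,4E)-5,9-dimethyl-2-(prop-1-en-2-yl)deca-4,8-dienoyl]-1,3-oxazolidin-2-one
Product: 12 (2S,4E)-5,9-dimethyl-2-(prop-1-en-2-yl)deca-4,8-dien-1-ol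
Conditions: LiBH4, MeOH (1 equiv), Et2O, 0 °C
Reagents that add atoms: none
Why: Reductive cleavage of the imide by borohydride (hydride attack at the exocyclic carbonyl) gives the primary alcohol without touching the α-stereocentre or the alkenes and returns the auxiliary.

**Step 7**
Reactants: 12 (2S,4E)-5,9-dimethyl-2-(prop-1-en-2-yl)deca-4,8-dien-1-ol
Product: 13 (2S,4E)-5,9-dimethyl-2-(prop-1-en-2-yl)deca-4,8-dien-1-yl trifluoromethanesulfonate
Conditions: Tf2O, 2,6-lutidine, CH2Cl2, −78 °C; used at once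
Reagents that add atoms: trifluoromethanesulfonic anhydride, O=S(=O)(OS(=O)(=O)C(F)(F)F)C(F)(F)F
Why: O-sulfonylation turns the β-branched primary alcohol into a leaving group reactive enough for C-alkylation of a hindered phenoxide carbon, and the stereocentre is not involved.

**Step 8**
Reactants: 6 allyl 3-[3,4-bis(allyloxy)benzoyl]-2,4,6-trihydroxybenzoate; 10 geranyl bromide
Product: 14 allyl 3-[3,4-bis(allyloxy)benzoyl]-5-geranyl-2,4,6-trihydroxybenzoate
Conditions: 10 (1.0 equiv), aq. KOH (3 equiv), THF–H2O, 0 °C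
Reagents that add atoms: none
Why: C-alkylation of the phenoxide (SN2 on the allylic bromide) can only occur at the single unsubstituted ring carbon, because the ester- and aroyl-bearing carbons are non-nucleophilic and all three hydroxyls are chelated, which also suppresses O-alkylation.

**Step 9**
Reactants: 14 allyl 3-[3,4-bis(allyloxy)benzoyl]-5-geranyl-2,4,6-trihydroxybenzoate; 13 (2S,4E)-5,9-dimethyl-2-(prop-1-en-2-yl)deca-4,8-dien-1-yl trifluoromethanesulfonate
Product: 15 allyl (3R)-5-[3,4-bis(allyloxy)benzoyl]-3-geranyl-3-[(2R,4E)-5,9-dimethyl-2-(prop-1-en-2-yl)deca-4,8-dien-1-yl]-2,6-dihydroxy-4-oxocyclohexa-1,5-diene-1-carboxylate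
Conditions: LiN(SiMe3)2 (3.3 equiv), THF–PhMe, −78 °C; 13 (1.2 equiv), −78 → 0 °C; 1 M HCl; preparative HPLC (epimer separation)
Reagents that add atoms: none
Why: Alkylative dearomatisation, in which the lithium triphenoxide is C-alkylated (SN2 at the primary triflate, the side-chain centre being untouched and becoming 2R only through a CIP priority change) at the geranyl-bearing carbon, the only nucleophilic one, creating the quaternary future C5 without facial control, so the 3R epimer is taken from the roughly 1:1 pair by HPLC.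

**Step 10**
Reactants: 15 allyl (3R)-5-[3,4-bis(allyloxy)benzoyl]-3-geranyl-3-[(2R,4E)-5,9-dimethyl-2-(prop-1-en-2-yl)deca-4,8-dien-1-yl]-2,6-dihydroxy-4-oxocyclohexa-1,5-diene-1-carboxylate
Product: 17 (6R)-2-(3,4-dihydroxybenzoyl)-6-geranyl-6-[(2R,4E)-5,9-dimethyl-2-(prop-1-en-2-yl)deca-4,8-dien-1-yl]-3,5-dihydroxycyclohexa-2,4-dien-1-one, via triketo acid 16 (not isolated)
Conditions: Pd(PPh3)4 (5 mol %), HCO2H–Et3N, THF, 30 °C
Reagents that add atoms: none
Why: Tsuji-type deallylation, in which zerovalent palladium ionises the allyl ester and both aryl allyl ethers to π-allyl complexes that formate reduces to propene, and the freed β-keto acid 16 decarboxylates at once, unmasking the blocked ring carbon as C–H without allyl transfer to carbon.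

**Step 11**
Reactants: 17 (6R)-2-(3,4-dihydroxybenzoyl)-6-geranyl-6-[(2R,4E)-5,9-dimethyl-2-(prop-1-en-2-yl)deca-4,8-dien-1-yl]-3,5-dihydroxycyclohexa-2,4-dien-1-one; 18 prenyl bromide
Product: 19 (6R)-2-(3,4-dihydroxybenzoyl)-6-geranyl-6-[(2R,4E)-5,9-dimethyl-2-(prop-1-en-2-yl)deca-4,8-dien-1-yl]-3,5-dihydroxy-4-prenylcyclohexa-2,4-dien-1-one
Conditions: 18 (1.1 equiv), NaHCO3, THF–H2O (degassed), 0 °C → rt
Reagents that add atoms: none
Why: C-alkylation of a vinylogous acid, in which bicarbonate ionises only the triketone (pKa about 5) and not the catechol, and the delocalised anion is prenylated in water at its only CH carbon, the future C1, leaving the quaternary centre untouched.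

**Step 12**
Reactants: 19 (6R)-2-(3,4-dihydroxybenzoyl)-6-geranyl-6-[(2R,4E)-5,9-dimethyl-2-(prop-1-en-2-yl)deca-4,8-dien-1-yl]-3,5-dihydroxy-4-prenylcyclohexa-2,4-dien-1-one
Product: 21 (1S,5S,7R)-3-(3,4-dihydroxybenzoyl)-5,7-digeranyl-4-hydroxy-8,8-dimethyl-1-prenylbicyclo[3.3.1]non-3-ene-2,9-dione (target), via tertiary carbocation 20 (not isolated)
Conditions: HCO2H (neat, degassed), 25 °C, dark
Reagents that add atoms: none
Why: Biomimetic cationic cyclisation (intramolecular Markovnikov alkylation of an enol by a tertiary carbocation), in which protonation of the 1,1-disubstituted alkene gives cation 20, O-capture is reversible in formic acid, and irreversible C–C bond formation from the prenylated enol carbon through a chair transition state with the C7 geranyl equatorial closes ring B, sets C1 as S and fixes the 5S,7R relation in a net isomerisation.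

**Compound list**
1 | 2,4,6-trihydroxybenzoic acid | OC(=O)c1c(O)cc(O)cc1O | starting material
2 | allyl 2,4,6-trihydroxybenzoate | C=CCOC(=O)c1c(O)cc(O)cc1O | intermediate
3 | 3,4-dihydroxybenzonitrile | N#Cc1ccc(O)c(O)c1 | starting material
4 | 3,4-bis(allyloxy)benzonitrile | N#Cc1ccc(OCC=C)c(OCC=C)c1 | intermediate
5 | allyl 3-{[3,4-bis(allyloxy)phenyl](iminio)methyl}-2,4,6-trihydroxybenzoate chloride (ketiminium chloride) | C=CCOC(=O)c1c(O)cc(O)c(C(=[NH2+])c2ccc(OCC=C)c(OCC=C)c2)c1O.[Cl-] | intermediate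
6 | allyl 3-[3,4-bis(allyloxy)benzoyl]-2,4,6-trihydroxybenzoate | C=CCOC(=O)c1c(O)cc(O)c(C(=O)c2ccc(OCC=C)c(OCC=C)c2)c1O | intermediate
7 | (S)-4-benzyl-1,3-oxazolidin-2-one | O=C1N[C@@H](Cc2ccccc2)CO1 | starting material
8 | 3-methylbut-2-enoyl chloride | CC(C)=CC(=O)Cl | starting material
9 | (4S)-4-benzyl-3-(3-methylbut-2-enoyl)-1,3-oxazolidin-2-one | CC(C)=CC(=O)N1[C@@H](Cc2ccccc2)COC1=O | intermediate
10 | geranyl bromide, (2E)-1-bromo-3,7-dimethylocta-2,6-diene | CC(C)=CCC/C(C)=C/CBr | starting material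
11 | (4S)-4-benzyl-3-[(2S,4E)-5,9-dimethyl-2-(prop-1-en-2-yl)deca-4,8-dienoyl]-1,3-oxazolidin-2-one | CC(C)=CCC/C(C)=C/C[C@@H](C(C)=C)C(=O)N1[C@@H](Cc2ccccc2)COC1=O | intermediate
12 | (2S,4E)-5,9-dimethyl-2-(prop-1-en-2-yl)deca-4,8-dien-1-ol | CC(C)=CCC/C(C)=C/C[C@@H](C(C)=C)CO | intermediate
13 | (2S,4E)-5,9-dimethyl-2-(prop-1-en-2-yl)deca-4,8-dien-1-yl trifluoromethanesulfonate | CC(C)=CCC/C(C)=C/C[C@@H](C(C)=C)COS(=O)(=O)C(F)(F)F | intermediate
14 | allyl 3-[3,4-bis(allyloxy)benzoyl]-5-geranyl-2,4,6-trihydroxybenzoate | C=CCOC(=O)c1c(O)c(C/C=C(\C)CCC=C(C)C)c(O)c(C(=O)c2ccc(OCC=C)c(OCC=C)c2)c1O | intermediate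
15 | allyl (3R)-5-[3,4-bis(allyloxy)benzoyl]-3-geranyl-3-[(2R,4E)-5,9-dimethyl-2-(prop-1-en-2-yl)deca-4,8-dien-1-yl]-2,6-dihydroxy-4-oxocyclohexa-1,5-diene-1-carboxylate | CC(C)=CCC/C(C)=C/C[C@@H](C(C)=C)C[C@@]1(C/C=C(\C)CCC=C(C)C)C(=O)C(C(=O)c2ccc(OCC=C)c(OCC=C)c2)=C(O)C(C(=O)OCC=C)=C1O | intermediate
16 | (3R)-5-(3,4-dihydroxybenzoyl)-3-geranyl-3-[(2R,4E)-5,9-dimethyl-2-(prop-1-en-2-yl)deca-4,8-dien-1-yl]-2,6-dihydroxy-4-oxocyclohexa-1,5-diene-1-carboxylic acid (triketo acid) | CC(C)=CCC/C(C)=C/C[C@@H](C(C)=C)C[C@@]1(C/C=C(\C)CCC=C(C)C)C(=O)C(C(=O)c2ccc(O)c(O)c2)=C(O)C(C(=O)O)=C1O | intermediate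
17 | (6R)-2-(3,4-dihydroxybenzoyl)-6-geranyl-6-[(2R,4E)-5,9-dimethyl-2-(prop-1-en-2-yl)deca-4,8-dien-1-yl]-3,5-dihydroxycyclohexa-2,4-dien-1-one | CC(C)=CCC/C(C)=C/C[C@@H](C(C)=C)C[C@@]1(C/C=C(\C)CCC=C(C)C)C(=O)C(C(=O)c2ccc(O)c(O)c2)=C(O)C=C1O | intermediate
18 | prenyl bromide, 1-bromo-3-methylbut-2-ene | CC(C)=CCBr | starting material
19 | (6R)-2-(3,4-dihydroxybenzoyl)-6-geranyl-6-[(2R,4E)-5,9-dimethyl-2-(prop-1-en-2-yl)deca-4,8-dien-1-yl]-3,5-dihydroxy-4-prenylcyclohexa-2,4-dien-1-one | CC(C)=CCC/C(C)=C/C[C@@H](C(C)=C)C[C@@]1(C/C=C(\C)CCC=C(C)C)C(=O)C(C(=O)c2ccc(O)c(O)c2)=C(O)C(CC=C(C)C)=C1O | intermediate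
20 | tertiary carbocation formed from 19 by protonation of the isopropenyl group (cation at the future C8) | CC(C)=CCC/C(C)=C/C[C@@H]([C+](C)C)C[C@@]1(C/C=C(\C)CCC=C(C)C)C(=O)C(C(=O)c2ccc(O)c(O)c2)=C(O)C(CC=C(C)C)=C1O | intermediate
21 | (1S,5S,7R)-3-(3,4-dihydroxybenzoyl)-5,7-digeranyl-4-hydroxy-8,8-dimethyl-1-prenylbicyclo[3.3.1]non-3-ene-2,9-dione (CNP0125932.1) | CC(C)=CCC/C(C)=C/C[C@@H]1C[C@]2(C/C=C(\C)CCC=C(C)C)C(=O)[C@@](CC=C(C)C)(C(=O)C(C(=O)c3ccc(O)c(O)c3)=C2O)C1(C)C | target

**Totals**
Total step count: 12.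
Longest linear sequence: 8 steps (steps 4, 5, 6, 7, 9, 10, 11, 12).

**Three steps most likely to fail**

Step 12 (cationic cyclisation). The risks are competing protonation of the geranyl and prenyl alkenes, O-cyclisation, and failure to join the two fully substituted carbons. The fallback sets out from 19 and comes back at 21, and it generates the cation without a free Brønsted acid acting on the other alkenes. Hg(OAc)2 (1 equiv, THF, −20 °C) reacts fastest with the 1,1-disubstituted alkene, and the enol oxygen next to the quaternary carbon closes a pyran. Demercuration with NaBH4/NaOH then gives the cyclic enol ether 6-(3,4-dihydroxybenzoyl)-3,4a-digeranyl-5-hydroxy-2,2-dimethyl-8-prenyl-2,3,4,4a-tetrahydro-7H-chromen-7-one F1 (centres as in 19). F1 is a vinylogous tert-alkyl ester, so BF3·OEt2 (CH2Cl2, −40 °C) ionises its C–O bond to the same cation as 20, which collapses at carbon to 21.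

Step 9 (quaternisation of a stabilised triphenoxide by a β-branched triflate). The risks are O-alkylation or no reaction. The fallback sets out from 6 and comes back at 15, and it reverses the order of the two C-alkylations. Triflate 13 first alkylates the free, unhindered carbon of 6 (LiN(SiMe3)2, THF, −78 → 0 °C) to give allyl 3-[3,4-bis(allyloxy)benzoyl]-5-[(2R,4E)-5,9-dimethyl-2-(prop-1-en-2-yl)deca-4,8-dien-1-yl]-2,4,6-trihydroxybenzoate F2. The quaternary centre is then closed with the small, reactive allylic bromide 10 (aq. KOH, THF–H2O, 0 °C), and the same HPLC separation gives 15.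

Step 3 (Hoesch acylation). The ring is deactivated by the ester and the nitrile is electron-rich. The fallback sets out from 4 and comes back at 6. Nitrile 4 is hydrolysed (KOH, EtOH–H2O, reflux) to 3,4-bis(allyloxy)benzoic acid F3. Compound 2 is then acylated with the mixed trifluoroacetic anhydride of F3 (trifluoroacetic anhydride, CH2Cl2, 0 °C → rt; then NaHCO3, MeOH to cleave O-trifluoroacetates). This is a Friedel–Crafts acylation by an acylium-type electrophile in place of the nitrilium ion, and it gives 6.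

**Further compounds**
F1 | step 12 | 6-(3,4-dihydroxybenzoyl)-3,4a-digeranyl-5-hydroxy-2,2-dimethyl-8-prenyl-2,3,4,4a-tetrahydro-7H-chromen-7-one (cyclic enol ether, centres as in 19) | CC(C)=CCC/C(C)=C/C[C@@H]1C[C@@]2(C/C=C(\C)CCC=C(C)C)C(O)=C(C(=O)c3ccc(O)c(O)c3)C(=O)C(CC=C(C)C)=C2OC1(C)C
F2 | step 9 | allyl 3-[3,4-bis(allyloxy)benzoyl]-5-[(2R,4E)-5,9-dimethyl-2-(prop-1-en-2-yl)deca-4,8-dien-1-yl]-2,4,6-trihydroxybenzoate | C=CCOC(=O)c1c(O)c(C[C@H](C(C)=C)C/C=C(\C)CCC=C(C)C)c(O)c(C(=O)c2ccc(OCC=C)c(OCC=C)c2)c1O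
F3 | step 3 | 3,4-bis(allyloxy)benzoic acid | OC(=O)c1ccc(OCC=C)c(OCC=C)c1
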